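**Strategy**

The route rests on cutting the O1–C8a bond of ring C. In the open form ring A is a 2,4-dimethoxyphenyl group on C4, and C8a is its only C–H carbon ortho to C4a (C5 carries OMe), within reach of the C2 hydroxyl. The key step uses that hydroxyl to direct palladium to C8a and then bonds O1 to C8a, closing ring C in one operation without touching C2 or C4. Its precursor is a (1S,3R)-1,3,3-triarylpropan-1-ol: rings B and D carry pivalates, and ring D one mesylate that marks the future O1 of the flavanone. Both stereocentres are set beforehand by catalysis; ring F is added afterwards.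

Key step: step 9

Remark: ring A must enter as a 2,4-dimethoxyphenyl group, because a 3,5-dimethoxyphenyl group on C4 would cyclise to the 6,8-dimethoxy isomer; the aryl donor is therefore 2,4-dimethoxyphenylboronic acid.
Remark: the carbon that becomes C8a is meta to both methoxy groups, so an arene radical cation of ring A would be attacked at C4a (spirocyclisation); hydroxyl-directed palladation is used instead.
Remark: the face selectivity of the rhodium–diene catalyst in step 7 is assigned by analogy with acyclic (E)-enones; the enantiomeric diene is equally available.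
Remark: in every flavan C2 is S and the ring D aryl at C4 is trans to the ring B aryl at C2; the CIP letter at C4 depends on the ring D substituents and is quoted only for the key-step product and the target.
Remark: "pivaloyloxy" is (2,2-dimethylpropanoyl)oxy and "mesyloxy" is (methanesulfonyl)oxy.

**Route**

Step 1
Reactants: 1 2,4,6-trihydroxybenzaldehyde
Product: 2 2-hydroxy-4,6-bis(pivaloyloxy)benzaldehyde
Conditions: PivCl (2.1 equiv), Et3N, CH2Cl2, −20 to 0 °C
Reagents that add atoms: pivaloyl chloride, CC(C)(C)C(=O)Cl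
Why: Regioselective O-acylation should esterify the para hydroxyl and one of the two equivalent ortho hydroxyls, while the last ortho hydroxyl, hydrogen-bonded to the formyl group and flanked by it, reacts much more slowly.

Step 2
Reactants: 2 2-hydroxy-4,6-bis(pivaloyloxy)benzaldehyde
Product: 3 2-(mesyloxy)-4,6-bis(pivaloyloxy)benzaldehyde
Conditions: MsCl, Et3N, CH2Cl2, 0 °C
Reagents that add atoms: methanesulfonyl chloride, CS(=O)(=O)Cl
Why: O-Sulfonylation of the remaining chelated phenol gives the one ring D oxygen a group that survives carbonate and can be removed later on its own.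

Step 3
Reactants: 4 4'-hydroxyacetophenone
Product: 5 4-acetylphenyl pivalate
Conditions: PivCl, Et3N, DMAP (cat.), CH2Cl2, 0 °C to rt
Reagents that add atoms: pivaloyl chloride, CC(C)(C)C(=O)Cl
Why: DMAP-catalysed O-acylation of the phenol gives an ester that keeps ring B electron-poor and tolerates the mildly basic steps better than an acetate would.

Step 4
Reactants: 5 4-acetylphenyl pivalate
Product: 6 4-(bromoacetyl)phenyl pivalate
Conditions: Br2 (1.0 equiv), HBr (cat.), AcOH/CH2Cl2, rt
Reagents that add atoms: bromine, BrBr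
Why: Acid-catalysed α-bromination through the enol should occur only at the methyl group, because the ring is deactivated by the acyl and acyloxy groups.

Step 5
Reactants: 6 4-(bromoacetyl)phenyl pivalate
Product: 8 1-(4-pivaloyloxyphenyl)-2-(triphenyl-λ5-phosphanylidene)ethan-1-one, via phosphonium bromide 7 (not isolated)
Conditions: PPh3, toluene, 60 °C; then Na2CO3 (aq), CH2Cl2, rt
Reagents that add atoms: triphenylphosphine, c1ccc(cc1)P(c1ccccc1)c1ccccc1
Why: SN2 quaternisation of PPh3 by the phenacyl bromide followed by deprotonation of the acidic CH2 group gives the carbonyl-stabilised ylide.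

Step 6
Reactants: 3 2-(mesyloxy)-4,6-bis(pivaloyloxy)benzaldehyde; 8 1-(4-pivaloyloxyphenyl)-2-(triphenyl-λ5-phosphanylidene)ethan-1-one
Product: 9 (E)-3-[2-(mesyloxy)-4,6-bis(pivaloyloxy)phenyl]-1-(4-pivaloyloxyphenyl)prop-2-en-1-one
Conditions: toluene, 100 °C
Reagents that add atoms: none
Why: Wittig olefination with a stabilised keto ylide should give the (E)-enone under neutral conditions that leave the aryl esters and the mesylate intact.

Step 7
Reactants: 9 (E)-3-[2-(mesyloxy)-4,6-bis(pivaloyloxy)phenyl]-1-(4-pivaloyloxyphenyl)prop-2-en-1-one; 10 2,4-dimethoxyphenylboronic acid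
Product: 11 (3R)-3-(2,4-dimethoxyphenyl)-3-[2-(mesyloxy)-4,6-bis(pivaloyloxy)phenyl]-1-(4-pivaloyloxyphenyl)propan-1-one
Conditions: [RhCl(C2H4)2]2 (2.5 mol %), (1S,4S)-2,5-diphenylbicyclo[2.2.2]octa-2,5-diene (5.5 mol %), KOH (0.2 equiv), 1,4-dioxane/H2O (10:1), 40 °C
Reagents that add atoms: none
Why: Hayashi–Miyaura asymmetric 1,4-addition, in which the aryl–rhodium species formed by transmetalation inserts the enone C=C bond and the C2-symmetric diene blocks one face of the bound enone, so that the aryl group is delivered to the β-carbon face that makes C3 (future flavan C4) R.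

Step 8
Reactants: 11 (3R)-3-(2,4-dimethoxyphenyl)-3-[2-(mesyloxy)-4,6-bis(pivaloyloxy)phenyl]-1-(4-pivaloyloxyphenyl)propan-1-one
Product: 12 (1S,3R)-3-(2,4-dimethoxyphenyl)-3-[2-(mesyloxy)-4,6-bis(pivaloyloxy)phenyl]-1-(4-pivaloyloxyphenyl)propan-1-ol
Conditions: (R)-1-methyl-3,3-diphenyltetrahydro-1H,3H-pyrrolo[1,2-c][1,3,2]oxazaborole ((R)-Me-CBS, 0.2 equiv), BH3·SMe2, THF, −20 °C; MeOH, then aqueous work-up
Reagents that add atoms: none
Why: Corey–Bakshi–Shibata reduction, in which the (R)-oxazaborolidine–borane complex binds the ketone with the aryl group as the large substituent and delivers hydride to give the (S)-carbinol (future flavan C2) under reagent control, independent of the remote C3 centre.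

Step 9
Reactants: 12 (1S,3R)-3-(2,4-dimethoxyphenyl)-3-[2-(mesyloxy)-4,6-bis(pivaloyloxy)phenyl]-1-(4-pivaloyloxyphenyl)propan-1-ol
Product: 13 (2S,4R)-5,7-dimethoxy-4-[2-(mesyloxy)-4,6-bis(pivaloyloxy)phenyl]-2-(4-pivaloyloxyphenyl)chromane (2,4-trans)
Conditions: Pd(OAc)2 (10 mol %), N-acetylglycine (20 mol %), PhI(OAc)2 (1.5 equiv), Li2CO3 (1.5 equiv), C6F6, 80 °C
Reagents that add atoms: none
Why: Proposed new method: the palladium alkoxide of 12 should direct carboxylate-assisted palladation to C8a, the only C–H carbon of ring A ortho to C4a, giving a seven-membered oxapalladacycle that PhI(OAc)2 oxidises to tetravalent palladium, from which C8a–O1 reductive elimination releases the chroman and returns divalent palladium. The closest known reaction type is the Pd(OAc)2/PhI(OAc)2 hydroxyl-directed C–H activation/C–O cyclisation of tertiary 2-arylethanols to dihydrobenzofurans; here the chain is one carbon longer and the alcohol is secondary and benzylic. Ring C closes as a six-membered ring by C(aryl)–O bond-forming reductive elimination inside the palladacycle, not by attack on the arene π system, which matters because C8a is meta to both methoxy groups. No stereocentre is formed: the C2–O bond is never broken and C4 is not ionised, so the (1S,3R) diad is carried into the (2S,4R) 2,4-trans flavan. Site selectivity is secured by the substrate, since ring A has a single ortho C–H, ring D has none and its esters shut down undirected palladation, and ring B could be reached only through a strained five-membered alkoxide palladacycle. The selectivity at risk is C–H cleavage against β-hydride elimination of the alkoxide to ketone 11, which the electron-poor pivaloyloxyphenyl ring and the amino acid ligand (known to accelerate hydroxyl-directed C–H cleavage) should favour, and any 11 formed is returned to step 8.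

Step 10
Reactants: 13 (2S,4R)-5,7-dimethoxy-4-[2-(mesyloxy)-4,6-bis(pivaloyloxy)phenyl]-2-(4-pivaloyloxyphenyl)chromane
Product: 15 (2S)-2,4-trans-4-[2,4-bis(benzyloxy)-6-(mesyloxy)phenyl]-2-(4-benzyloxyphenyl)-5,7-dimethoxychromane, via triphenol mesylate 14 (not isolated)
Conditions: K2CO3, MeOH/THF, 20–40 °C; evaporate; BnBr, K2CO3, DMF, 20 °C
Reagents that add atoms: benzyl bromide, BrCc1ccccc1
Why: Carbonate-catalysed transesterification frees the three phenols and Williamson etherification benzylates them in the same flask, while the aryl mesylate resists carbonate and keeps the future flavanone oxygen distinct.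

Step 11
Reactants: 15 (2S)-2,4-trans-4-[2,4-bis(benzyloxy)-6-(mesyloxy)phenyl]-2-(4-benzyloxyphenyl)-5,7-dimethoxychromane
Product: 16 (2S)-2,4-trans-4-[2,4-bis(benzyloxy)-6-hydroxyphenyl]-2-(4-benzyloxyphenyl)-5,7-dimethoxychromane
Conditions: KOH, MeOH/1,4-dioxane/H2O, 80 °C; then HCl (aq)
Reagents that add atoms: none
Why: Hydrolytic cleavage of the aryl methanesulfonate by hydroxide at sulfur frees the single ring D phenol ortho to C4, the benzyl ethers and the chroman being inert to base.

Step 12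
Reactants: 16 (2S)-2,4-trans-4-[2,4-bis(benzyloxy)-6-hydroxyphenyl]-2-(4-benzyloxyphenyl)-5,7-dimethoxychromane; 17 ethyl (R)-3-hydroxy-3-phenylpropanoate
Product: 18 ethyl (3S)-3-{3,5-bis(benzyloxy)-2-[(2S)-2,4-trans-2-(4-benzyloxyphenyl)-5,7-dimethoxychroman-4-yl]phenoxy}-3-phenylpropanoate
Conditions: PPh3, DIAD, toluene, 0 °C to rt
Reagents that add atoms: none
Why: Mitsunobu etherification, in which the phenol (the only acidic group) displaces the oxyphosphonium-activated secondary benzylic alcohol by SN2 with inversion, so the (R)-alcohol gives the (S)-aryl ether that becomes flavanone C2.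

Step 13
Reactants: 18 ethyl (3S)-3-{3,5-bis(benzyloxy)-2-[(2S)-2,4-trans-2-(4-benzyloxyphenyl)-5,7-dimethoxychroman-4-yl]phenoxy}-3-phenylpropanoate
Product: 19 (3S)-3-{3,5-bis(benzyloxy)-2-[(2S)-2,4-trans-2-(4-benzyloxyphenyl)-5,7-dimethoxychroman-4-yl]phenoxy}-3-phenylpropanoic acid
Conditions: LiOH, THF/MeOH/H2O, 0 °C; then HCl (aq)
Reagents that add atoms: lithium hydroxide, [Li+].[OH-]
Why: Saponification of the ethyl ester, run cold so that attack of hydroxide at the ester carbonyl outpaces E1cB loss of the aryloxide.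

Step 14
Reactants: 19 (3S)-3-{3,5-bis(benzyloxy)-2-[(2S)-2,4-trans-2-(4-benzyloxyphenyl)-5,7-dimethoxychroman-4-yl]phenoxy}-3-phenylpropanoic acid
Product: 21 (2S)-5,7-bis(benzyloxy)-8-[(2S)-2,4-trans-2-(4-benzyloxyphenyl)-5,7-dimethoxychroman-4-yl]-2-phenylchroman-4-one, via mixed trifluoroacetic anhydride 20 (not isolated)
Conditions: (CF3CO)2O (1.2 equiv), CH2Cl2, −10 to 0 °C
Reagents that add atoms: none
Why: Intramolecular Friedel–Crafts acylation through the mixed anhydride, in which the tethered acyl group can reach only the ring D carbon ortho to the ether oxygen, a position activated by three alkoxy groups, so ring F closes as the six-membered ketone without touching the stereocentres.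

Step 15
Reactants: 21 (2S)-5,7-bis(benzyloxy)-8-[(2S)-2,4-trans-2-(4-benzyloxyphenyl)-5,7-dimethoxychroman-4-yl]-2-phenylchroman-4-one
Product: 22 (2S)-5,7-dihydroxy-8-[(2S,4R)-2-(4-hydroxyphenyl)-5,7-dimethoxychroman-4-yl]-2-phenylchroman-4-one (CNP0188217.1)
Conditions: H2 (1 atm), 10% Pd/C, EtOAc/MeOH, rt
Reagents that add atoms: none
Why: Heterogeneous hydrogenolysis of the three benzyl ethers under neutral conditions, which avoids base-induced opening of the flavanone and should leave the aryl ketone and the cyclic benzylic ethers in place.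

**Compound list**

1 | 2,4,6-trihydroxybenzaldehyde | O=Cc1c(O)cc(O)cc1O | starting material
2 | 2-hydroxy-4,6-bis(pivaloyloxy)benzaldehyde | O=Cc1c(O)cc(OC(=O)C(C)(C)C)cc1OC(=O)C(C)(C)C | intermediate
3 | 2-(mesyloxy)-4,6-bis(pivaloyloxy)benzaldehyde | O=Cc1c(OS(C)(=O)=O)cc(OC(=O)C(C)(C)C)cc1OC(=O)C(C)(C)C | intermediate
4 | 4'-hydroxyacetophenone | CC(=O)c1ccc(O)cc1 | starting material
5 | 4-acetylphenyl pivalate | CC(=O)c1ccc(OC(=O)C(C)(C)C)cc1 | intermediate
6 | 4-(bromoacetyl)phenyl pivalate | O=C(CBr)c1ccc(OC(=O)C(C)(C)C)cc1 | intermediate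
7 | [2-oxo-2-(4-pivaloyloxyphenyl)ethyl]triphenylphosphonium bromide | O=C(C[P+](c1ccccc1)(c1ccccc1)c1ccccc1)c1ccc(OC(=O)C(C)(C)C)cc1.[Br-] | intermediate
8 | 1-(4-pivaloyloxyphenyl)-2-(triphenyl-λ5-phosphanylidene)ethan-1-one | O=C(C=P(c1ccccc1)(c1ccccc1)c1ccccc1)c1ccc(OC(=O)C(C)(C)C)cc1 | intermediate
9 | (E)-3-[2-(mesyloxy)-4,6-bis(pivaloyloxy)phenyl]-1-(4-pivaloyloxyphenyl)prop-2-en-1-one | O=C(/C=C/c1c(OS(C)(=O)=O)cc(OC(=O)C(C)(C)C)cc1OC(=O)C(C)(C)C)c1ccc(OC(=O)C(C)(C)C)cc1 | intermediate
10 | 2,4-dimethoxyphenylboronic acid | COc1ccc(B(O)O)c(OC)c1 | starting material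
11 | (3R)-3-(2,4-dimethoxyphenyl)-3-[2-(mesyloxy)-4,6-bis(pivaloyloxy)phenyl]-1-(4-pivaloyloxyphenyl)propan-1-one | O=C(C[C@H](c1ccc(OC)cc1OC)c1c(OS(C)(=O)=O)cc(OC(=O)C(C)(C)C)cc1OC(=O)C(C)(C)C)c1ccc(OC(=O)C(C)(C)C)cc1 | intermediate
12 | (1S,3R)-3-(2,4-dimethoxyphenyl)-3-[2-(mesyloxy)-4,6-bis(pivaloyloxy)phenyl]-1-(4-pivaloyloxyphenyl)propan-1-ol | O[C@H](c1ccc(OC(=O)C(C)(C)C)cc1)C[C@H](c1ccc(OC)cc1OC)c1c(OS(C)(=O)=O)cc(OC(=O)C(C)(C)C)cc1OC(=O)C(C)(C)C | intermediate
13 | (2S,4R)-5,7-dimethoxy-4-[2-(mesyloxy)-4,6-bis(pivaloyloxy)phenyl]-2-(4-pivaloyloxyphenyl)chromane | COc1cc(OC)c2c(c1)O[C@H](c1ccc(OC(=O)C(C)(C)C)cc1)C[C@H]2c1c(OS(C)(=O)=O)cc(OC(=O)C(C)(C)C)cc1OC(=O)C(C)(C)C | intermediate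
14 | (2S)-2,4-trans-4-[2,4-dihydroxy-6-(mesyloxy)phenyl]-2-(4-hydroxyphenyl)-5,7-dimethoxychromane | COc1cc(OC)c2c(c1)O[C@H](c1ccc(O)cc1)C[C@H]2c1c(OS(C)(=O)=O)cc(O)cc1O | intermediate
15 | (2S)-2,4-trans-4-[2,4-bis(benzyloxy)-6-(mesyloxy)phenyl]-2-(4-benzyloxyphenyl)-5,7-dimethoxychromane | COc1cc(OC)c2c(c1)O[C@H](c1ccc(OCc3ccccc3)cc1)C[C@H]2c1c(OS(C)(=O)=O)cc(OCc2ccccc2)cc1OCc1ccccc1 | intermediate
16 | (2S)-2,4-trans-4-[2,4-bis(benzyloxy)-6-hydroxyphenyl]-2-(4-benzyloxyphenyl)-5,7-dimethoxychromane | COc1cc(OC)c2c(c1)O[C@H](c1ccc(OCc3ccccc3)cc1)C[C@H]2c1c(O)cc(OCc2ccccc2)cc1OCc1ccccc1 | intermediate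
17 | ethyl (R)-3-hydroxy-3-phenylpropanoate | CCOC(=O)C[C@@H](O)c1ccccc1 | starting material
18 | ethyl (3S)-3-{3,5-bis(benzyloxy)-2-[(2S)-2,4-trans-2-(4-benzyloxyphenyl)-5,7-dimethoxychroman-4-yl]phenoxy}-3-phenylpropanoate | COc1cc(OC)c2c(c1)O[C@H](c1ccc(OCc3ccccc3)cc1)C[C@H]2c1c(O[C@H](c2ccccc2)CC(=O)OCC)cc(OCc2ccccc2)cc1OCc1ccccc1 | intermediate
19 | (3S)-3-{3,5-bis(benzyloxy)-2-[(2S)-2,4-trans-2-(4-benzyloxyphenyl)-5,7-dimethoxychroman-4-yl]phenoxy}-3-phenylpropanoic acid | COc1cc(OC)c2c(c1)O[C@H](c1ccc(OCc3ccccc3)cc1)C[C@H]2c1c(O[C@H](c2ccccc2)CC(=O)O)cc(OCc2ccccc2)cc1OCc1ccccc1 | intermediate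
20 | mixed anhydride of 19 with trifluoroacetic acid | COc1cc(OC)c2c(c1)O[C@H](c1ccc(OCc3ccccc3)cc1)C[C@H]2c1c(O[C@H](c2ccccc2)CC(=O)OC(=O)C(F)(F)F)cc(OCc2ccccc2)cc1OCc1ccccc1 | intermediate
21 | (2S)-5,7-bis(benzyloxy)-8-[(2S)-2,4-trans-2-(4-benzyloxyphenyl)-5,7-dimethoxychroman-4-yl]-2-phenylchroman-4-one | COc1cc(OC)c2c(c1)O[C@H](c1ccc(OCc3ccccc3)cc1)C[C@H]2c1c(OCc2ccccc2)cc(OCc2ccccc2)c2c1O[C@H](c1ccccc1)CC2=O | intermediate
22 | (2S)-5,7-dihydroxy-8-[(2S,4R)-2-(4-hydroxyphenyl)-5,7-dimethoxychroman-4-yl]-2-phenylchroman-4-one | COc1cc(OC)c2c(c1)O[C@H](c1ccc(O)cc1)C[C@H]2c1c(O)cc(O)c2c1O[C@H](c1ccccc1)CC2=O | target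

**Totals and risks**

Total step count: 15. Longest linear sequence: 13 steps (steps 3–15, from 4).

Steps most likely to fail:

1. Step 9 (proposed new method). The palladium alkoxide may undergo β-hydride elimination to the ketone faster than the arene C–H bond is cleaved through the seven-membered palladacycle, and acetate may be transferred to C8a in place of O1. Fallback, known chemistry with a different order of bond formation: the flavan is made with O1 already on ring A and ring D is attached last by Friedel–Crafts alkylation. This sequence replaces steps 1–11; it does not branch from an intermediate but sets out from purchased 5,7-dimethoxychromone and comes back to the route at 16. Asymmetric 1,4-addition of 4-(benzyloxy)phenylboronic acid ([RhCl(C2H4)2]2, (1S,4S)-2,5-diphenylbicyclo[2.2.2]octa-2,5-diene, KOH, dioxane/H2O) should give (2S)-2-(4-benzyloxyphenyl)-5,7-dimethoxychroman-4-one F1. NaBH4 reduces it to the flavan-4-ol F2. BF3·OEt2 in CH2Cl2 at −40 °C ionises this alcohol to the C4 cation stabilised by O1 and the 5,7-methoxy groups. 3,5-Bis(benzyloxy)phenol captures the cation through the carbon between its hydroxyl and a benzyloxy group, on the face away from the C2 aryl group, to give 16; the isomer alkylated para to the hydroxyl is removed by chromatography.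

2. Step 7. Migratory insertion at a β-carbon flanked by two ortho substituents may be slower than protodeboronation of the ortho-methoxy boronic acid, and face discrimination may be poor. Fallback, from 9 to 12: the aryl group is introduced by electrophilic aromatic substitution in place of an aryl–rhodium species. TfOH-catalysed Friedel–Crafts hydroarylation of 9 with 1,3-dimethoxybenzene, which reacts at its C4 and so delivers the 2,4-dimethoxyphenyl group, gives the racemic ketone F3. Reduction as in step 8 then gives 12 together with its (1S,3S) diastereomer F4, which is removed by chromatography.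

3. Step 12. The oxyphosphonium ion of the benzylic β-hydroxy ester may ionise (loss of inversion) or eliminate to ethyl cinnamate before the hindered phenol attacks. Fallback, from 16 to 21: flavanone C2 is set by catalyst-controlled conjugate arylation of a chromone in place of SN2 inversion. The sodium phenoxide of 16 (NaH, THF) opens β-propiolactone at its O–CH2 carbon to give the 3-aryloxypropanoic acid F5. (CF3CO)2O closes it to the chroman-4-one F6. TMSOTf/Et3N gives the silyl enol ether F7, and Pd(OAc)2 in MeCN (Saegusa–Ito oxidation) gives the chromone F8. [RhCl(C2H4)2]2 with (1S,4S)-2,5-diphenylbicyclo[2.2.2]octa-2,5-diene and phenylboronic acid then gives 21.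

**Further compounds**

F1 | step 9 | (2S)-2-(4-benzyloxyphenyl)-5,7-dimethoxychroman-4-one | COc1cc(OC)c2c(c1)O[C@H](c1ccc(OCc3ccccc3)cc1)CC2=O
F2 | step 9 | (2S)-2-(4-benzyloxyphenyl)-5,7-dimethoxychroman-4-ol (C4 epimers) | COc1cc(OC)c2c(c1)O[C@H](c1ccc(OCc3ccccc3)cc1)CC2O
F3 | step 7 | racemic 3-(2,4-dimethoxyphenyl)-3-[2-(mesyloxy)-4,6-bis(pivaloyloxy)phenyl]-1-(4-pivaloyloxyphenyl)propan-1-one | O=C(CC(c1ccc(OC)cc1OC)c1c(OS(C)(=O)=O)cc(OC(=O)C(C)(C)C)cc1OC(=O)C(C)(C)C)c1ccc(OC(=O)C(C)(C)C)cc1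
F4 | step 7 | (1S,3S)-3-(2,4-dimethoxyphenyl)-3-[2-(mesyloxy)-4,6-bis(pivaloyloxy)phenyl]-1-(4-pivaloyloxyphenyl)propan-1-ol | O[C@H](c1ccc(OC(=O)C(C)(C)C)cc1)C[C@@H](c1ccc(OC)cc1OC)c1c(OS(C)(=O)=O)cc(OC(=O)C(C)(C)C)cc1OC(=O)C(C)(C)C
F5 | step 12 | 3-{3,5-bis(benzyloxy)-2-[(2S)-2,4-trans-2-(4-benzyloxyphenyl)-5,7-dimethoxychroman-4-yl]phenoxy}propanoic acid | COc1cc(OC)c2c(c1)O[C@H](c1ccc(OCc3ccccc3)cc1)C[C@H]2c1c(OCCC(=O)O)cc(OCc2ccccc2)cc1OCc1ccccc1
F6 | step 12 | 5,7-bis(benzyloxy)-8-[(2S)-2,4-trans-2-(4-benzyloxyphenyl)-5,7-dimethoxychroman-4-yl]chroman-4-one | COc1cc(OC)c2c(c1)O[C@H](c1ccc(OCc3ccccc3)cc1)C[C@H]2c1c(OCc2ccccc2)cc(OCc2ccccc2)c2c1OCCC2=O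
F7 | step 12 | 5,7-bis(benzyloxy)-8-[(2S)-2,4-trans-2-(4-benzyloxyphenyl)-5,7-dimethoxychroman-4-yl]-4-(trimethylsilyloxy)-2H-chromene | COc1cc(OC)c2c(c1)O[C@H](c1ccc(OCc3ccccc3)cc1)C[C@H]2c1c(OCc2ccccc2)cc(OCc2ccccc2)c2c1OCC=C2O[Si](C)(C)C
F8 | step 12 | 5,7-bis(benzyloxy)-8-[(2S)-2,4-trans-2-(4-benzyloxyphenyl)-5,7-dimethoxychroman-4-yl]-4H-chromen-4-one | COc1cc(OC)c2c(c1)O[C@H](c1ccc(OCc3ccccc3)cc1)C[C@H]2c1c(OCc2ccccc2)cc(OCc2ccccc2)c2c1OC=CC2=O
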